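**Retrosynthetic overview**
Numbering (hexahydrobenzofuran): ring A is the carbocycle C3a–C4–C5–C6–C7–C7a and ring B is the dihydrofuran O1–C2–C3–C3a–C7a. The polyene chain sits on C2.
1. The last C–C bond is a Suzuki–Miyaura coupling between an (E)-iodopropenyl group on C2 and a C13 pentaenyl boronate made from the C10 trienedial.
2. Both rings come from one acyclic α-allenol-ene in a single operation. Ring B closes first (O1–C7a) and ring A closes last (C3a–C4).
3. Enabling feature: C3a is vinylic, lies between C3 and the O-bearing quaternary C7a, and carries the gem-dimethyl carbon C4. C3=C3a=C7a can therefore be an allene whose central carbon becomes a C3a–Pd bond when O1 attacks C7a. C4 plus one of its methyl groups can be a 2-methylallyl alkene that this bond adds to 6-exo, leaving a CH2–Pd without β-hydrogen that hydride turns into the second methyl.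
4. Stereocentres: C7a comes from a Sharpless epoxide, relayed centre → axis → centre. C6 comes from reagent-controlled methallylboration. C2 comes from catalytic asymmetric alkynylation.

Key step: step 11

Assumption 1: the (R,R) antipode of ProPhenol is taken to give the (3R)-carbinol 12; if the sense is opposite, the (S,S) antipode is used.
Assumption 2: the copper hydride displacement in step 10 is taken to run overall anti (syn-hydrocupration, anti-elimination).

Step 1
Reactants: 1 (E)-3-methylpent-2-en-4-yn-1-ol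
Product: 2 [(2S,3S)-3-ethynyl-3-methyloxiran-2-yl]methanol
Conditions: Ti(OiPr)4 (10 mol %), L-(+)-diethyl tartrate (12 mol %), t-BuOOH, 4 Å MS, CH2Cl2, −20 °C
Reagents that add atoms: tert-butyl hydroperoxide, CC(C)(C)OO
Why: Sharpless asymmetric epoxidation of an (E)-trisubstituted allylic alcohol, in which the L-(+)-tartrate catalyst delivers oxygen to the face that gives the (2S,3S)-epoxide and so fixes the C–O bond of the later C7a.

Step 2
Reactants: 2 [(2S,3S)-3-ethynyl-3-methyloxiran-2-yl]methanol
Product: 3 (2R,3S)-3-ethynyl-3-methyloxirane-2-carbaldehyde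
Conditions: TEMPO (10 mol %), PhI(OAc)2 (1.1 equiv), CH2Cl2, 0 °C to rt
Reagents that add atoms: none
Why: Oxoammonium (TEMPO) oxidation of a primary alcohol stops at the aldehyde and should leave epoxide, alkyne and both stereocentres untouched (the descriptor at C2 changes only through priorities).

Step 3
Reactants: 3 (2R,3S)-3-ethynyl-3-methyloxirane-2-carbaldehyde
Product: 4 (1S)-1-[(2S,3S)-3-ethynyl-3-methyloxiran-2-yl]-3-methylbut-3-en-1-ol
Conditions: (−)-Ipc2BOMe, CH2=C(CH3)CH2MgCl, Et2O, −78 °C to rt; 3, −78 °C; HOCH2CH2NH2, rt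
Reagents that add atoms: 2-methylallylmagnesium chloride, C=C(C)C[Mg]Cl
Why: Brown asymmetric methallylboration through a closed chair transition state, in which the (+)-α-pinene-derived borane should override the bias of the epoxy aldehyde and set the (S)-carbinol that becomes C6.

Step 4
Reactants: 4 (1S)-1-[(2S,3S)-3-ethynyl-3-methyloxiran-2-yl]-3-methylbut-3-en-1-ol
Product: 5 (3R,5S)-3,7-dimethyloct-7-en-1-yne-3,5-diol
Conditions: LiEt3BH (3.5 equiv), THF, 0 °C to rt; H2O
Reagents that add atoms: none
Why: SN2 hydride opening of a 2,3-epoxy alcohol at the secondary epoxide carbon, since the other one is quaternary, gives the 1,3-diol with the tertiary C–O bond unchanged, and triethylborohydride does not hydrometalate the alkyne.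

Step 5
Reactants: 5 (3R,5S)-3,7-dimethyloct-7-en-1-yne-3,5-diol
Product: 6 (3R,5S)-5-[(tert-butyldimethylsilyl)oxy]-3,7-dimethyloct-7-en-1-yn-3-ol
Conditions: TBSCl (1.1 equiv), imidazole (2.5 equiv), DMF, 0 °C to rt
Reagents that add atoms: tert-butyldimethylsilyl chloride, CC(C)(C)[Si](C)(C)Cl
Why: Standard silylation should take the secondary hydroxyl and leave the hindered tertiary propargylic one free.

Step 6
Reactants: 6 (3R,5S)-5-[(tert-butyldimethylsilyl)oxy]-3,7-dimethyloct-7-en-1-yn-3-ol
Product: 7 (3R,5S)-5-[(tert-butyldimethylsilyl)oxy]-3,7-dimethyloct-7-en-1-yn-3-yl methyl carbonate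
Conditions: n-BuLi (1.0 equiv), THF, −78 °C; ClCO2Me, −78 to 0 °C
Reagents that add atoms: methyl chloroformate, COC(=O)Cl
Why: One equivalent of base removes the hydroxyl proton, which is far more acidic than the alkyne C–H, and O-acylation of the lithium alkoxide installs the propargylic leaving group without touching the stereocentre.

Step 7
Reactants: 8 3-(trimethylsilyl)prop-2-yn-1-ol
Product: 10 (E)-2-methyl-3-(trimethylsilyl)prop-2-en-1-ol, via magnesacycle 9 (not isolated)
Conditions: MeMgBr (3 equiv), CuI (10 mol %), Et2O, −10 °C to rt; aq. NH4Cl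
Reagents that add atoms: methylmagnesium bromide, C[Mg]Br
Why: Copper-catalysed anti-carbomagnesiation of a propargylic alcohol puts methyl on C2 and magnesium on the silyl-bearing carbon, held cis to the alkoxide in 9, so protonolysis with retention should give the E-vinylsilane.

Step 8
Reactants: 10 (E)-2-methyl-3-(trimethylsilyl)prop-2-en-1-ol
Product: 11 (E)-2-methyl-3-(trimethylsilyl)prop-2-enal
Conditions: MnO2 (15 equiv), CH2Cl2, rt
Reagents that add atoms: none
Why: MnO2 oxidation of an allylic alcohol gives the enal without E/Z isomerisation.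

Step 9
Reactants: 7 (3R,5S)-5-[(tert-butyldimethylsilyl)oxy]-3,7-dimethyloct-7-en-1-yn-3-yl methyl carbonate; 11 (E)-2-methyl-3-(trimethylsilyl)prop-2-enal
Product: 12 (1E,3R,6R,8S)-8-[(tert-butyldimethylsilyl)oxy]-3-hydroxy-2,6,10-trimethyl-1-(trimethylsilyl)undeca-1,10-dien-4-yn-6-yl methyl carbonate
Conditions: (R,R)-ProPhenol (20 mol %), Me2Zn (3 equiv), Ph3PO (40 mol %), toluene, 4 °C
Reagents that add atoms: none
Why: Dinuclear zinc (ProPhenol) catalysed asymmetric alkynylation of an α-branched enal, in which the catalyst alone sets the carbinol that becomes C2, remote from and independent of the two existing centres.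

Step 10
Reactants: 12 (1E,3R,6R,8S)-8-[(tert-butyldimethylsilyl)oxy]-3-hydroxy-2,6,10-trimethyl-1-(trimethylsilyl)undeca-1,10-dien-4-yn-6-yl methyl carbonate
Product: 14 (1E,3R,8S)-8-[(tert-butyldimethylsilyl)oxy]-2,6,10-trimethyl-1-(trimethylsilyl)undeca-1,4,5,10-tetraen-3-ol with the (M) [aR] allene axis C4=C5=C6, via silyl ether 13 (not isolated)
Conditions: (IPr)CuCl (5 mol %), NaOtBu (5 mol %), MeSiH(OMe)2 (3 equiv), toluene, 0 °C; then NH4F, MeOH
Reagents that add atoms: none
Why: Carbene–copper hydride catalysed SN2' reduction of a propargylic carbonate delivers hydride anti to the leaving group, so the (6R) centre is converted into the (M) axis, while the carbinol is silylated in passing to 13 and freed again by methanolysis.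

Step 11
Reactants: 14 (1E,3R,8S)-8-[(tert-butyldimethylsilyl)oxy]-2,6,10-trimethyl-1-(trimethylsilyl)undeca-1,4,5,10-tetraen-3-ol, (M) axis
Product: 17 tert-butyldimethylsilyl ether of (2R,6S,7aR)-4,4,7a-trimethyl-2-[(E)-1-(trimethylsilyl)prop-1-en-2-yl]-2,4,5,6,7,7a-hexahydro-1-benzofuran-6-ol, via alkenylpalladium chloride 15 (not isolated), via alkylpalladium chloride 16 (not isolated)
Conditions: PdCl2(MeCN)2 (1.1 equiv), Na2CO3 (3 equiv), THF (high dilution), −20 °C to rt; then NaBH4 (4 equiv), MeOH, −40 °C
Reagents that add atoms: none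
Why: Proposed new method: divalent palladium binds the C7a=C3a π bond of the allene on the face away from the carbinol, O1 attacks C7a (5-endo-trig anti-oxypalladation, ring B) while Na2CO3 takes up the HCl, and this gives the σ-alkenylpalladium 15 with the metal on C3a. Complex 15 then adds syn across the tethered 1,1-disubstituted alkene (6-exo-trig carbopalladation, ring A, C3a–C4 bond) to the neopentyl-type σ-alkylpalladium 16, which has no β-hydrogen and persists until NaBH4 replaces Pd by H, turning CH2Pd into the second methyl group on C4. The closest known reaction types are the PdCl2-promoted cyclisation of α-allenols with Heck-type capture of the dihydrofuranyl–palladium bond by external alkenes, intramolecular 6-exo Heck closures that build quaternary carbons, and borohydride cleavage of stable σ-alkylpalladium chlorides; what is new is their union in one flask on an allenol-ene. The only new stereocentre, C7a, is fixed by axis-to-centre chirality transfer: O1 hangs on C2, which lies on one side of the C7a=C3a π bond, so it can reach C7a from one face only and the (M) axis gives (7aR), while C2 and C6 are spectators and C4 ends achiral. The step needs insertion to outrun protonolysis of 15, which is secured by the base, by intramolecularity and by high dilution that also suppresses capture of 15 by a second allene. It also needs exo rather than endo insertion (secured by the four-atom tether C7a–C7–C6–C5) and no erosion of the axis before cyclisation (secured by low temperature and a full equivalent of metal, so that no free allene lingers).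

Step 12
Reactants: 17 tert-butyldimethylsilyl ether of (2R,6S,7aR)-4,4,7a-trimethyl-2-[(E)-1-(trimethylsilyl)prop-1-en-2-yl]-2,4,5,6,7,7a-hexahydro-1-benzofuran-6-ol
Product: 18 tert-butyldimethylsilyl ether of (2R,6S,7aR)-2-[(E)-1-iodoprop-1-en-2-yl]-4,4,7a-trimethyl-2,4,5,6,7,7a-hexahydro-1-benzofuran-6-ol
Conditions: NIS (1.2 equiv), 2,6-lutidine (0.5 equiv), (CF3)2CHOH, 0 °C
Reagents that add atoms: N-iodosuccinimide, O=C1CCC(=O)N1I
Why: Ipso-iododesilylation of a vinylsilane through a β-silyl cation proceeds with retention in this solvent, and the vinylsilane should react ahead of the ring alkene C3=C3a, which is shielded by two quaternary carbons.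

Step 13
Reactants: 19 (2E,4E,6E)-2,7-dimethylocta-2,4,6-trienedial
Product: 20 ethyl (2E,4E,6E,8E)-4,9-dimethyl-10-oxodeca-2,4,6,8-tetraenoate
Conditions: Ph3P=CHCO2Et (1.0 equiv), CH2Cl2, 0 °C to rt, dark
Reagents that add atoms: (ethoxycarbonylmethylene)triphenylphosphorane, CCOC(=O)C=P(c1ccccc1)(c1ccccc1)c1ccccc1
Why: Wittig olefination with a stabilised ylide is E-selective, and one equivalent on the symmetric dialdehyde should stop mainly at the mono-adduct.

Step 14
Reactants: 20 ethyl (2E,4E,6E,8E)-4,9-dimethyl-10-oxodeca-2,4,6,8-tetraenoate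
Product: 21 ethyl (2E,4E,6E,8E,10E)-4,9-dimethyl-11-(4,4,5,5-tetramethyl-1,3,2-dioxaborolan-2-yl)undeca-2,4,6,8,10-pentaenoate
Conditions: Cl2CHBpin (2 equiv), CrCl2 (8 equiv), LiI (4 equiv), THF, rt, dark
Reagents that add atoms: 2-(dichloromethyl)-4,4,5,5-tetramethyl-1,3,2-dioxaborolane, ClC(Cl)B1OC(C)(C)C(C)(C)O1
Why: Takai–Utimoto olefination with a geminal dichromium boryl reagent converts the aldehyde into the (E)-alkenylboronate and tolerates the ester and the polyene.

Step 15
Reactants: 21 ethyl (2E,4E,6E,8E,10E)-4,9-dimethyl-11-(4,4,5,5-tetramethyl-1,3,2-dioxaborolan-2-yl)undeca-2,4,6,8,10-pentaenoate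
Product: 22 (2E,4E,6E,8E,10E)-4,9-dimethyl-11-(4,4,5,5-tetramethyl-1,3,2-dioxaborolan-2-yl)undeca-2,4,6,8,10-pentaen-1-ol
Conditions: i-Bu2AlH (2.5 equiv), CH2Cl2, −78 °C; Rochelle salt
Reagents that add atoms: none
Why: 1,2-Reduction of a conjugated ester by i-Bu2AlH gives the allylic alcohol, and the pinacol boronate should survive at low temperature.

Step 16
Reactants: 18 tert-butyldimethylsilyl ether of (2R,6S,7aR)-2-[(E)-1-iodoprop-1-en-2-yl]-4,4,7a-trimethyl-2,4,5,6,7,7a-hexahydro-1-benzofuran-6-ol; 22 (2E,4E,6E,8E,10E)-4,9-dimethyl-11-(4,4,5,5-tetramethyl-1,3,2-dioxaborolan-2-yl)undeca-2,4,6,8,10-pentaen-1-ol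
Product: 23 6-O-tert-butyldimethylsilyl ether of the target
Conditions: Pd(OAc)2 (5 mol %), SPhos (10 mol %), K3PO4 (3 equiv), THF–H2O, rt, degassed, dark
Reagents that add atoms: none
Why: Suzuki–Miyaura coupling of an alkenyl iodide with an alkenyl boronate retains both alkene geometries, and the mild base at room temperature should not touch the doubly allylic C2–H.

Step 17
Reactants: 23 6-O-tert-butyldimethylsilyl ether of the target
Product: 24 (2R,6S,7aR)-2-[(2E,4E,6E,8E,10E,12E)-14-hydroxy-6,11-dimethyltetradeca-2,4,6,8,10,12-hexaen-2-yl]-4,4,7a-trimethyl-2,4,5,6,7,7a-hexahydro-1-benzofuran-6-ol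
Conditions: Bu4NF (3 equiv), THF, 0 °C to rt, dark
Reagents that add atoms: none
Why: Fluoride-induced desilylation frees the axial C6 hydroxyl under non-acidic conditions, so the acid-labile C2–O1 bond and with it the C2 configuration are kept.

**Compound list**
1 | (E)-3-methylpent-2-en-4-yn-1-ol | OC/C=C(C)/C#C | starting material
2 | [(2S,3S)-3-ethynyl-3-methyloxiran-2-yl]methanol | OC[C@@H]1O[C@@]1(C)C#C | intermediate
3 | (2R,3S)-3-ethynyl-3-methyloxirane-2-carbaldehyde | O=C[C@@H]1O[C@@]1(C)C#C | intermediate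
4 | (1S)-1-[(2S,3S)-3-ethynyl-3-methyloxiran-2-yl]-3-methylbut-3-en-1-ol | C=C(C)C[C@H](O)[C@@H]1O[C@@]1(C)C#C | intermediate
5 | (3R,5S)-3,7-dimethyloct-7-en-1-yne-3,5-diol | C=C(C)C[C@H](O)C[C@@](C#C)(C)O | intermediate
6 | (3R,5S)-5-[(tert-butyldimethylsilyl)oxy]-3,7-dimethyloct-7-en-1-yn-3-ol | C=C(C)C[C@H](O[Si](C)(C)C(C)(C)C)C[C@@](C#C)(C)O | intermediate
7 | (3R,5S)-5-[(tert-butyldimethylsilyl)oxy]-3,7-dimethyloct-7-en-1-yn-3-yl methyl carbonate | C=C(C)C[C@H](O[Si](C)(C)C(C)(C)C)C[C@@](C#C)(C)OC(=O)OC | intermediate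
8 | 3-(trimethylsilyl)prop-2-yn-1-ol | C[Si](C)(C)C#CCO | starting material
9 | 4-methyl-3-(trimethylsilyl)-2,5-dihydro-1,2-oxamagnesole (chelated alkenylmagnesium alkoxide) | C[Si](C)(C)C1=C(C)CO[Mg]1 | intermediate
10 | (E)-2-methyl-3-(trimethylsilyl)prop-2-en-1-ol | OC/C(C)=C/[Si](C)(C)C | intermediate
11 | (E)-2-methyl-3-(trimethylsilyl)prop-2-enal | O=C/C(C)=C/[Si](C)(C)C | intermediate
12 | (1E,3R,6R,8S)-8-[(tert-butyldimethylsilyl)oxy]-3-hydroxy-2,6,10-trimethyl-1-(trimethylsilyl)undeca-1,10-dien-4-yn-6-yl methyl carbonate | C=C(C)C[C@H](O[Si](C)(C)C(C)(C)C)C[C@@](C#C[C@@H](O)/C(C)=C/[Si](C)(C)C)(C)OC(=O)OC | intermediate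
13 | 3-O-[dimethoxy(methyl)silyl] ether of allenol 14 | C=C(C)C[C@H](O[Si](C)(C)C(C)(C)C)CC(C)=[C@]=C[C@@H](O[Si](C)(OC)OC)/C(C)=C/[Si](C)(C)C | intermediate
14 | (1E,3R,8S)-8-[(tert-butyldimethylsilyl)oxy]-2,6,10-trimethyl-1-(trimethylsilyl)undeca-1,4,5,10-tetraen-3-ol, (M) [aR] axis | C=C(C)C[C@H](O[Si](C)(C)C(C)(C)C)CC(C)=[C@]=C[C@@H](O)/C(C)=C/[Si](C)(C)C | intermediate
15 | chloro(2,5-dihydrofuran-3-yl)palladium with ring B closed, Pd on C3a and the side chain on C7a still open | C[Si](C)(C)/C=C(\C)[C@H]1C=C([Pd]Cl)[C@@](C)(C[C@@H](O[Si](C)(C)C(C)(C)C)CC(C)=C)O1 | intermediate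
16 | chloro[(hexahydrobenzofuran-4-yl)methyl]palladium with rings A and B closed, C4 bearing CH3 and CH2PdCl (either C4 epimer, inconsequential) | C[Si](C)(C)/C=C(\C)[C@H]1C=C2C(C)(C[Pd]Cl)C[C@H](O[Si](C)(C)C(C)(C)C)C[C@@]2(C)O1 | intermediate
17 | tert-butyldimethylsilyl ether of (2R,6S,7aR)-4,4,7a-trimethyl-2-[(E)-1-(trimethylsilyl)prop-1-en-2-yl]-2,4,5,6,7,7a-hexahydro-1-benzofuran-6-ol | C[Si](C)(C)/C=C(\C)[C@H]1C=C2C(C)(C)C[C@H](O[Si](C)(C)C(C)(C)C)C[C@@]2(C)O1 | intermediate
18 | tert-butyldimethylsilyl ether of (2R,6S,7aR)-2-[(E)-1-iodoprop-1-en-2-yl]-4,4,7a-trimethyl-2,4,5,6,7,7a-hexahydro-1-benzofuran-6-ol | I/C=C(\C)[C@H]1C=C2C(C)(C)C[C@H](O[Si](C)(C)C(C)(C)C)C[C@@]2(C)O1 | intermediate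
19 | (2E,4E,6E)-2,7-dimethylocta-2,4,6-trienedial | O=C/C(C)=C/C=C/C=C(C)/C=O | starting material
20 | ethyl (2E,4E,6E,8E)-4,9-dimethyl-10-oxodeca-2,4,6,8-tetraenoate | CCOC(=O)/C=C/C(C)=C/C=C/C=C(C)/C=O | intermediate
21 | ethyl (2E,4E,6E,8E,10E)-4,9-dimethyl-11-(4,4,5,5-tetramethyl-1,3,2-dioxaborolan-2-yl)undeca-2,4,6,8,10-pentaenoate | CCOC(=O)/C=C/C(C)=C/C=C/C=C(C)/C=C/B1OC(C)(C)C(C)(C)O1 | intermediate
22 | (2E,4E,6E,8E,10E)-4,9-dimethyl-11-(4,4,5,5-tetramethyl-1,3,2-dioxaborolan-2-yl)undeca-2,4,6,8,10-pentaen-1-ol | OC/C=C/C(C)=C/C=C/C=C(C)/C=C/B1OC(C)(C)C(C)(C)O1 | intermediate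
23 | 6-O-tert-butyldimethylsilyl ether of the target | CC(/C=C/C=C(\C)[C@H]1C=C2C(C)(C)C[C@H](O[Si](C)(C)C(C)(C)C)C[C@@]2(C)O1)=C\C=C\C=C(C)\C=C\CO | intermediate
24 | (2R,6S,7aR)-2-[(2E,4E,6E,8E,10E,12E)-14-hydroxy-6,11-dimethyltetradeca-2,4,6,8,10,12-hexaen-2-yl]-4,4,7a-trimethyl-2,4,5,6,7,7a-hexahydro-1-benzofuran-6-ol | CC(/C=C/C=C(\C)[C@H]1C=C2C(C)(C)C[C@H](O)C[C@@]2(C)O1)=C\C=C\C=C(C)\C=C\CO | target

**Step count**
Total step count: 17.
Longest linear sequence: 12 (steps 1–6, 9–12, 16, 17).

**Steps most likely to fail**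

Step 11 (key step). The alkenyl–palladium bond of 15 may be protonated before it inserts. Chloride may add to the allene or scramble its axis. The insertion may be slowed by the 1,3-diaxial crowding that builds up in ring A.
The fallback sets out from 14 and returns at 17, and splits the event into two known reactions. Electrophilic iodocyclisation of the allenol (I2, NaHCO3, CH2Cl2, −20 °C) closes ring B with the same axis-to-centre transfer. It gives the 3-iodo-2,5-dihydrofuran that carries the open silyloxy-methylpentenyl side chain, F1. A classical reductive Heck cyclisation then closes ring A 6-exo [Pd(OAc)2, PPh3, HCO2Na, Et4NCl, DMF, 80 °C]. Formate-derived hydride captures the neopentyl palladium species to give 17.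

Step 10. Hydrocupration may occur in the wrong sense next to the carbinol. Fidelity of the centre-to-axis transfer may be lost. The allene may be reduced further.
The fallback sets out from 12 and returns at 14. It replaces the addition–elimination at copper by ionisation chemistry, namely palladium-catalysed formate hydrogenolysis of the propargylic carbonate [Pd2(dba)3, PBu3, HCO2NH4, THF, rt]. Zerovalent palladium displaces the carbonate anti to give an allenylpalladium formate. This loses CO2 and reductively eliminates with retention, so the same (M) axis results. The free carbinol needs no silylation, and no new compound is made (F0).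

Step 4. The SN2 attack at the epoxide carbon, which is flanked by an alkoxide-bearing carbon and a quaternary carbon, may be sluggish. Payne migration of the epoxide or SN2' attack through the alkyne may then take over.
The fallback sets out from 2 and returns at 5, and changes the order of events. The epoxide is opened first on the unhindered primary epoxy alcohol (LiEt3BH, THF, 0 °C) to give (R)-3-methylpent-4-yne-1,3-diol F2. The primary hydroxyl is then oxidised selectively [TEMPO, PhI(OAc)2] to give (R)-3-hydroxy-3-methylpent-4-ynal F3. The same Brown methallylboration at −78 °C, which tolerates the tertiary hydroxyl, gives 5.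

**Further compounds**
F1 | step 11 | 3-iodo-2,5-dihydrofuran with ring B closed, iodine on the later C3a, (2R,7aR) in benzofuran numbering | C[Si](C)(C)/C=C(\C)[C@H]1C=C(I)[C@@](C)(C[C@@H](O[Si](C)(C)C(C)(C)C)CC(C)=C)O1
F0 | step 10 | none | none
F2 | step 4 | (R)-3-methylpent-4-yne-1,3-diol | OCC[C@@](C#C)(C)O
F3 | step 4 | (R)-3-hydroxy-3-methylpent-4-ynal | O=CC[C@@](C#C)(C)O
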